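**Assumptions:** The target is (2S)-5,7,3',5'-tetrahydroxy-6,8-diprenylflavanone. From the SMILES, the C2 centre is S (O > aryl > C3 > H). I assume a cinchona primary-amine catalyst of the right pseudo-enantiomer delivers the (S)-flavanone, and that this is confirmed by a small catalyst screen.

**Retrosynthesis**
- The final ring-forming step is the intramolecular oxa-Michael closure of a 2'-hydroxychalcone. This forms the pyranone ring and sets C2.
- The chalcone comes from a Claisen–Schmidt condensation of 3',5'-diprenyl-4',6'-bis-MOM-2'-hydroxyacetophenone with 3,5-bis(MOMO)benzaldehyde.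
- The acetophenone comes from direct C,C-diprenylation of phloroacetophenone, followed by MOM protection of two of its three phenols.
- All four phenols are released together in the last step, so there is no late prenylation.

**Route**

Step 1
Reactants: 1 (2,4,6-trihydroxyacetophenone, phloroacetophenone); 2 (prenyl bromide, 3-methylbut-2-enyl bromide)
Product: 3 (2',4',6'-trihydroxy-3',5'-diprenylacetophenone)
Conditions: 2 (2.2 equiv), KOH (aq.), MeOH, 0 °C → rt; chromatographic separation from mono- and tri-prenylated products
Reagents that add atoms: prenyl bromide, CC(C)=CCBr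
Why: The phloroglucinol-type phenoxide reacts at carbon (C-alkylation) at the two ring positions ortho/para to the OH groups. This is an SN2 C-prenylation, and no stereocentre is formed.

Step 2
Reactants: 3; 4 (chloromethyl methyl ether, MOMCl)
Product: 5 (1-[2-hydroxy-4,6-bis(methoxymethoxy)-3,5-bis(3-methylbut-2-enyl)phenyl]ethanone)
Conditions: NaH (2.1 equiv), then 4 (2.2 equiv), DMF/THF, 0 °C
Reagents that add atoms: MOMCl, COCCl
Why: The 4'-OH (para to the acyl group) and one 2'/6'-OH are the most acidic. They are alkylated as the dianion, while the remaining OH is locked in a hydrogen bond to the carbonyl and survives. This is Williamson-type MOM protection.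

Step 3
Reactants: 6 (3,5-dihydroxybenzaldehyde); 4 (MOMCl)
Product: 7 (3,5-bis(methoxymethoxy)benzaldehyde)
Conditions: 4 (2.5 equiv), i-Pr2NEt, CH2Cl2, 0 °C → rt
Reagents that add atoms: MOMCl, COCCl
Why: Both phenols are converted to MOM ethers, which tolerate the basic condensation and the prenyl groups. The B-ring phenols therefore cannot interfere with the oxa-Michael step.

Step 4
Reactants: 5; 7
Product: 8 ((E)-2'-hydroxychalcone, 1-[2-hydroxy-4,6-bis(MOMO)-3,5-diprenylphenyl]-3-[3,5-bis(MOMO)phenyl]prop-2-en-1-one)
Conditions: KOH (aq.), EtOH, rt; quench with NH4Cl at 0 °C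
Reagents that add atoms: none
Why: This is a Claisen–Schmidt (aldol condensation/dehydration) that gives the E-enone. Any racemic flavanone formed in base re-opens to the chalcone phenoxide, so the material is funnelled to 8 before the asymmetric step.

Step 5
Reactants: 8
Product: 9 ((2S)-5,7,3',5'-tetrakis(MOMO)-6,8-diprenylflavanone)
Conditions: 9-amino-9-deoxy-epi-quinine (20 mol%), PhCO2H (40 mol%), toluene, 40 °C, 2–3 d
Reagents that add atoms: none
Why: This is an asymmetric intramolecular oxa-Michael addition (6-endo). The catalyst forms an iminium with the enone, the chiral ammonium directs the phenol onto one enantioface, and C2 is set as (S) by the choice of quinine- or quinidine-derived amine. The mild, weakly acidic conditions avoid retro-Michael racemisation.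

Step 6
Reactants: 9
Product: 10 (target)
Conditions: Amberlyst-15, MeOH, 40 °C (or HCl/MeOH)
Reagents that add atoms: none
Why: Acid-catalysed acetal cleavage removes all four MOM groups and releases the four phenols. Acid does not touch the C2 stereocentre, and a flavanone is stable to acid, unlike base, which would ring-open it. The prenyl groups survive these mild conditions.

**Checks**
- The A ring in 9 and 10 is C6-prenyl, C7-O, C8-prenyl, C8a-O, C4a-C(=O), C5-O, matching the target.
- The B ring is 3,5-dioxygenated.
- The SMILES neighbour order at C2 is identical in 9 and 10 (C3, H, aryl, O), so both are (S).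
- Atoms balance in every step: Step 4 loses H2O, Step 5 is an isomerisation, and Step 6 swaps four CH2OCH3 groups for H.

**Compound list**
1 | 2,4,6-trihydroxyacetophenone | CC(=O)c1c(O)cc(O)cc1O | starting material
2 | prenyl bromide | CC(C)=CCBr | starting material
3 | 2',4',6'-trihydroxy-3',5'-diprenylacetophenone | CC(=O)c1c(O)c(CC=C(C)C)c(O)c(CC=C(C)C)c1O | intermediate
4 | chloromethyl methyl ether (MOMCl) | COCCl | starting material
5 | 2'-hydroxy-4',6'-bis(MOMO)-3',5'-diprenylacetophenone | CC(=O)c1c(O)c(CC=C(C)C)c(OCOC)c(CC=C(C)C)c1OCOC | intermediate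
6 | 3,5-dihydroxybenzaldehyde | O=Cc1cc(O)cc(O)c1 | starting material
7 | 3,5-bis(MOMO)benzaldehyde | O=Cc1cc(OCOC)cc(OCOC)c1 | intermediate
8 | (E)-chalcone, tetra-MOM | CC(C)=CCc1c(OCOC)c(CC=C(C)C)c(OCOC)c(C(=O)/C=C/c2cc(OCOC)cc(OCOC)c2)c1O | intermediate
9 | (2S)-tetra-MOM-6,8-diprenylflavanone | CC(C)=CCc1c(OCOC)c(CC=C(C)C)c2c(c1OCOC)C(=O)C[C@@H](c1cc(OCOC)cc(OCOC)c1)O2 | intermediate
10 | (2S)-5,7,3',5'-tetrahydroxy-6,8-diprenylflavanone (CID26213315) | CC(C)=CCc1c(O)c(CC=C(C)C)c2c(c1O)C(=O)C[C@@H](c1cc(O)cc(O)c1)O2 | target

**Total steps:** 6 (Steps 1–6, with Step 3 a parallel branch).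
**Longest linear sequence:** 5 steps (1 → 3 → 5 → 8 → 9 → 10, i.e. Steps 1, 2, 4, 5, 6).

**Three steps most likely to fail**
1. **Step 1 (diprenylation).** Mono-, tri- and O-prenylated by-products lower the yield of 3.
   - Fallback: make 2,4-diprenylphloroglucinol by acid-catalysed prenylation of phloroglucinol with 2-methylbut-3-en-2-ol, then regioselectively acetylate it (AcCl, Lewis acid) to give 3.
2. **Step 5 (asymmetric oxa-Michael).** The electron-rich, hydrogen-bonded chalcone is sluggish, and the racemic background reaction may erode ee.
   - Fallback: cyclise 8 to racemic 9 (NaOAc, EtOH), then separate the enantiomers by preparative chiral HPLC.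
   - Alternative fallback: build the 6,8-diprenyl-5,7-bis(MOMO)chromone and add 3,5-bis(MOMO)phenylboronic acid by Pd/chiral pyridine-oxazoline asymmetric conjugate addition.
3. **Step 6 (global MOM removal).** Acid may cyclise an ortho-prenylphenol to a chroman or partly degrade the flavanone.
   - Fallback: change the protecting-group strategy. Use allyl ethers on all four phenols in Steps 2–3, and remove them in the last step under neutral conditions (Pd(PPh3)4, PhSiH3 or morpholine).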